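**Retrosynthetic overview**

- The target is epigallocatechin-(4β→8)-epigallocatechin 3-O-gallate-(4β→8)-epigallocatechin; the last step is hydrogenolysis of its octadeca-O-benzyl ether.
- Key disconnection: the bottom unit is cut at C4(middle)–C8(bottom) and at O1–C2(bottom). This gives a 4-arylthio dimer (top and middle units, all rings complete) and an open-chain cis-epoxy phenol (a seco-epigallocatechin); the two are united and the pyran ring is closed in one flask.
- Enabling feature: in the bottom unit O1 sits on C8a, ortho to the interflavan carbon C8 and 1,5 to the benzylic C2 that carries the 3,4,5-trioxygenated ring B. One free phenolic OH therefore directs the Friedel–Crafts union to C8 and then opens a C2–C3 cis-epoxide at C2 (6-endo), so the cis-epoxide becomes the 2,3-cis flavan-3-ol and the linkage is 4→8 by construction.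
- Dimer: two C4 substitutions with orthogonal leaving groups (2-ethoxyethoxy for a hard Lewis acid, arylthio for silver) on units made from (−)-epigallocatechin. Epoxy phenol: cinnamylation of 3,5-bis(benzyloxy)phenol, E→Z isomerisation, catalytic asymmetric epoxidation.
- Ring order: rings A, B and C of the top and middle units come from the chiral pool, the aromatic rings of the bottom unit are bought, and ring C of the bottom unit is closed last.

Key step: step 12

Assumption: the facial sense of the (S,S)-manganese salen catalyst on the Z-alkene of step 10 is taken to follow that of simple cis-β-alkylstyrenes (benzylic carbon S); if it proved opposite, the (R,R)-catalyst would be used.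

Step 1
Reactants: 1 (−)-epigallocatechin
Product: 2 5,7,3′,4′,5′-penta-O-benzyl-(−)-epigallocatechin
Conditions: BnBr (5.5 equiv), K2CO3, DMF, 0 °C → rt, argon
Reagents that add atoms: benzyl bromide, BrCc1ccccc1
Why: Williamson etherification of the five phenolic hydroxyls under weak carbonate base, which should leave the less acidic secondary 3-OH free and the stereocentres at C2 and C3 untouched.

Step 2
Reactants: 2 penta-O-benzyl-epigallocatechin
Product: 3 (2R,3R,4S)-4-(2-ethoxyethoxy) derivative of 2 (4β, 3,4-trans)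
Conditions: DDQ (2 equiv), 2-ethoxyethanol (5 equiv), CH2Cl2, rt
Reagents that add atoms: 2-ethoxyethanol, CCOCCO
Why: DDQ abstracts hydride from the benzylic C4, which is activated by the ring A oxygens, and the cation is trapped by the alcohol on the β-face, anti to the 2-aryl and 3-hydroxyl groups, so the new C4 stereocentre should be 3,4-trans (benzylic oxidation with alcohol trapping).

Step 3
Reactants: 3 4β-(2-ethoxyethoxy) flavan-3-ol; 4 3,4,5-tris(benzyloxy)benzoic acid
Product: 5 3-O-[3,4,5-tris(benzyloxy)benzoyl] ester of 3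
Conditions: DCC, DMAP, CH2Cl2, rt
Reagents that add atoms: none
Why: Steglich esterification of the secondary 3-OH, which also installs the acyl group that later directs the substitutions at C4 by neighbouring-group participation.

Step 4
Reactants: 5 galloylated 4β-(2-ethoxyethoxy) flavan
Product: 6 (2R,3S,4S)-4-[(2,6-dimethylphenyl)sulfanyl] analogue of 5 (4β, 3,4-trans)
Conditions: 2,6-dimethylbenzenethiol (3 equiv), BF3·OEt2, CH2Cl2, −78 → −30 °C
Reagents that add atoms: 2,6-dimethylbenzenethiol, Cc1cccc(C)c1S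
Why: The hard Lewis acid ionises the C4–O bond to a cation bridged on the α-face by the galloyl carbonyl, so the excess thiol should enter from the β-face and give the 3,4-trans thioether (SN1-type thioetherification), a leaving group inert to boron Lewis acids but labile to silver.

Step 5
Reactants: 3 4β-(2-ethoxyethoxy) flavan-3-ol (top unit electrophile); 6 4β-arylthio gallate (3 equiv, surplus recovered)
Product: 7 trideca-O-benzyl epigallocatechin-(4β→8)-[4β-(2,6-dimethylphenylsulfanyl)epigallocatechin 3-O-gallate]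
Conditions: BF3·OEt2, CH2Cl2, −78 → −40 °C, slow addition of 3
Reagents that add atoms: none
Why: BF3 ionises only the oxygen leaving group of 3, and C8 of 6 (ortho to the ring oxygen, para to the 5-benzyloxy group, used in excess to suppress self-condensation of 3) attacks the cation on the β-face anti to the 2-aryl and 3-hydroxyl groups, setting C4 of the top unit 3,4-trans (interflavan Friedel–Crafts alkylation with orthogonal leaving groups).

Step 6
Reactants: 8 3,4,5-tris(benzyloxy)benzaldehyde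
Product: 9 1-[3,4,5-tris(benzyloxy)phenyl]prop-2-en-1-ol (racemic)
Conditions: vinylmagnesium bromide, THF, −78 → 0 °C; aq. NH4Cl
Reagents that add atoms: vinylmagnesium bromide, C=C[Mg]Br
Why: 1,2-Addition of the Grignard reagent to the aldehyde gives the aryl vinyl carbinol, whose stereocentre is lost in the next step.

Step 7
Reactants: 9 aryl vinyl carbinol; 10 3,5-bis(benzyloxy)phenol (2 equiv)
Product: 11 (E)-3,5-bis(benzyloxy)-2-{3-[3,4,5-tris(benzyloxy)phenyl]prop-2-en-1-yl}phenol
Conditions: H2SO4/SiO2 (cat.), CH2Cl2, rt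
Reagents that add atoms: none
Why: Acid ionises 9 with loss of water to the 1-arylallyl cation, which alkylates the phenol at its terminal carbon and ortho to the free hydroxyl, so the conjugated E-alkene should form under thermodynamic control (dehydrative Friedel–Crafts allylation).

Step 8
Reactants: 11 (E)-cinnamyl phenol
Product: 12 tert-butyldimethylsilyl ether of 11
Conditions: TBSCl, imidazole, DMF, rt
Reagents that add atoms: tert-butyldimethylsilyl chloride, CC(C)(C)[Si](C)(C)Cl
Why: Standard silylation of the phenol, needed because the free electron-rich phenol would not survive the oxidant of step 10.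

Step 9
Reactants: 12 (E)-alkene silyl ether
Product: 13 (Z)-isomer of 12
Conditions: fac-Ir(ppy)3 (ppy = 2-phenylpyridinato; 1 mol%), blue LEDs, degassed MeCN/THF, rt
Reagents that add atoms: none
Why: Triplet energy transfer from the excited iridium complex isomerises the planar E-styrene whereas the twisted Z-styrene is a poorer acceptor and should accumulate (photocatalytic contra-thermodynamic E→Z isomerisation), which provides the cis geometry that the invertive ring closure of step 12 converts into the 2,3-cis flavan.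

Step 10
Reactants: 13 (Z)-alkene silyl ether
Product: 14 tert-butyl{3,5-bis(benzyloxy)-2-[((2R,3S)-3-(3,4,5-tris(benzyloxy)phenyl)oxiran-2-yl)methyl]phenoxy}dimethylsilane (cis-epoxide)
Conditions: (S,S)-(salen)MnCl [salen = N,N′-bis(3,5-di-tert-butylsalicylidene)-1,2-cyclohexanediamine dianion] (5 mol%), mCPBA, NMO, CH2Cl2, −78 °C
Reagents that add atoms: meta-chloroperbenzoic acid, OOC(=O)c1cccc(Cl)c1
Why: Jacobsen–Katsuki epoxidation of a cis-β-alkylstyrene, in which the chiral salen ligand on trivalent manganese selects the alkene face and thereby sets both epoxide carbons (benzylic carbon S, its neighbour R) while the low-temperature peracid variant limits leakage to the trans-epoxide.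

Step 11
Reactants: 14 silylated cis-epoxide
Product: 15 3,5-bis(benzyloxy)-2-{[(2R,3S)-3-(3,4,5-tris(benzyloxy)phenyl)oxiran-2-yl]methyl}phenol
Conditions: TBAF, AcOH (1.2 equiv per fluoride), THF, −20 °C; cold NaHCO3 wash; used at once without chromatography
Reagents that add atoms: none
Why: Fluoride cleaves the aryl silyl ether while acetic acid keeps the liberated phenol protonated, so the acid- and base-sensitive cis-epoxide should survive until the union.

Step 12
Reactants: 7 dimer thioether (1 equiv); 15 cis-epoxy phenol (2.5 equiv)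
Product: 17 octadeca-O-benzyl ether of the target, via seco-trimer cis-epoxy phenol 16 (not isolated)
Conditions: AgBF4 (1.3 equiv), 2,6-di-tert-butyl-4-methylpyridine (1.2 equiv), 4 Å MS, CH2Cl2/THF, −40 °C; then CSA (0.5 equiv), −40 → 0 °C
Reagents that add atoms: none
Why: Thiophilic monovalent silver ionises the C4–S bond of 7 under buffered conditions, the 3-O-galloyl carbonyl bridges the cation on the α-face, and the ring carbon of 15 ortho to its free hydroxyl attacks from the β-face to give 16, after which the pyridinium salt formed and the added CSA protonate the epoxide and the same hydroxyl opens it at the benzylic carbon. The closest known reaction types are the silver-promoted Friedel–Crafts union of 4-thioflavans with free phenolic nucleophiles and the acid-catalysed endo opening of aryl epoxides by a neighbouring hydroxyl. The pyran ring of the bottom unit closes in the 6-endo-tet mode by O1–C2 bond formation. C4 of the middle unit is set 3,4-trans by substrate control (neighbouring galloyl group and 2-aryl group on the α-face), C2 of the bottom unit is set by inversion at the epoxide carbon, and C3 is carried over from the catalyst-made epoxide, so the cis-epoxide is relayed into the 2,3-cis flavan-3-ol. The step needs ortho regioselectivity in the union, secured by the small hydroxyl flank as against the carbon between two benzyloxy groups, and this makes the linkage 4→8 by construction once that hydroxyl has become O1. It also needs 6-endo rather than 5-exo opening and an invertive rather than a cationic course, secured by the electron-rich ring B on C2 (benzylic activation under acid), by the weak buffered acid at low temperature and by the twisted 4-benzyloxy group that makes ring B only a moderate cation stabiliser.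

Step 13
Reactants: 17 octadeca-O-benzyl trimer
Product: 18 epigallocatechin-(4β→8)-epigallocatechin 3-O-gallate-(4β→8)-epigallocatechin (target)
Conditions: H2 (1 atm), Pd(OH)2/C, THF/MeOH/H2O, rt
Reagents that add atoms: none
Why: Hydrogenolysis of the eighteen benzyl ethers over palladium hydroxide on carbon, conditions under which the benzylic C2–O1 bonds of flavans, the gallate ester and the interflavan bonds are expected to persist.

**Compound list**

1 | (−)-epigallocatechin, (2R,3R)-2-(3,4,5-trihydroxyphenyl)chromane-3,5,7-triol | O[C@@H]1Cc2c(O)cc(O)cc2O[C@@H]1c1cc(O)c(O)c(O)c1 | starting material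

2 | (2R,3R)-5,7-bis(benzyloxy)-2-[3,4,5-tris(benzyloxy)phenyl]chroman-3-ol | O[C@@H]1Cc2c(OCc9ccccc9)cc(OCc9ccccc9)cc2O[C@@H]1c8cc(OCc9ccccc9)c(OCc9ccccc9)c(OCc9ccccc9)c8 | intermediate

3 | (2R,3R,4S)-5,7-bis(benzyloxy)-4-(2-ethoxyethoxy)-2-[3,4,5-tris(benzyloxy)phenyl]chroman-3-ol | CCOCCO[C@H]1c2c(OCc9ccccc9)cc(OCc9ccccc9)cc2O[C@H](c8cc(OCc9ccccc9)c(OCc9ccccc9)c(OCc9ccccc9)c8)[C@@H]1O | intermediate

4 | 3,4,5-tris(benzyloxy)benzoic acid | OC(=O)c1cc(OCc2ccccc2)c(OCc2ccccc2)c(OCc2ccccc2)c1 | starting material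

5 | (2R,3R,4S)-5,7-bis(benzyloxy)-4-(2-ethoxyethoxy)-2-[3,4,5-tris(benzyloxy)phenyl]chroman-3-yl 3,4,5-tris(benzyloxy)benzoate | CCOCCO[C@H]1c2c(OCc9ccccc9)cc(OCc9ccccc9)cc2O[C@H](c8cc(OCc9ccccc9)c(OCc9ccccc9)c(OCc9ccccc9)c8)[C@@H]1OC(=O)c8cc(OCc9ccccc9)c(OCc9ccccc9)c(OCc9ccccc9)c8 | intermediate

6 | (2R,3S,4S)-5,7-bis(benzyloxy)-4-[(2,6-dimethylphenyl)sulfanyl]-2-[3,4,5-tris(benzyloxy)phenyl]chroman-3-yl 3,4,5-tris(benzyloxy)benzoate | Cc1cccc(C)c1S[C@H]1c2c(OCc9ccccc9)cc(OCc9ccccc9)cc2O[C@H](c8cc(OCc9ccccc9)c(OCc9ccccc9)c(OCc9ccccc9)c8)[C@@H]1OC(=O)c8cc(OCc9ccccc9)c(OCc9ccccc9)c(OCc9ccccc9)c8 | intermediate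

7 | trideca-O-benzyl epigallocatechin-(4β→8)-[4β-(2,6-dimethylphenylsulfanyl)epigallocatechin 3-O-gallate]; 3-OH of the top unit free | Cc1cccc(C)c1S[C@H]1c2c(OCc9ccccc9)cc(OCc9ccccc9)c([C@H]3c4c(OCc9ccccc9)cc(OCc9ccccc9)cc4O[C@H](c8cc(OCc9ccccc9)c(OCc9ccccc9)c(OCc9ccccc9)c8)[C@@H]3O)c2O[C@H](c8cc(OCc9ccccc9)c(OCc9ccccc9)c(OCc9ccccc9)c8)[C@@H]1OC(=O)c8cc(OCc9ccccc9)c(OCc9ccccc9)c(OCc9ccccc9)c8 | intermediate

8 | 3,4,5-tris(benzyloxy)benzaldehyde | O=Cc1cc(OCc2ccccc2)c(OCc2ccccc2)c(OCc2ccccc2)c1 | starting material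

9 | 1-[3,4,5-tris(benzyloxy)phenyl]prop-2-en-1-ol (racemic) | C=CC(O)c1cc(OCc2ccccc2)c(OCc2ccccc2)c(OCc2ccccc2)c1 | intermediate

10 | 3,5-bis(benzyloxy)phenol | Oc1cc(OCc2ccccc2)cc(OCc2ccccc2)c1 | starting material

11 | (E)-3,5-bis(benzyloxy)-2-{3-[3,4,5-tris(benzyloxy)phenyl]prop-2-en-1-yl}phenol | Oc1cc(OCc2ccccc2)cc(OCc2ccccc2)c1C/C=C/c1cc(OCc2ccccc2)c(OCc2ccccc2)c(OCc2ccccc2)c1 | intermediate

12 | tert-butyldimethylsilyl ether of 11 (E) | CC(C)(C)[Si](C)(C)Oc1cc(OCc2ccccc2)cc(OCc2ccccc2)c1C/C=C/c1cc(OCc2ccccc2)c(OCc2ccccc2)c(OCc2ccccc2)c1 | intermediate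

13 | (Z)-isomer of 12 | CC(C)(C)[Si](C)(C)Oc1cc(OCc2ccccc2)cc(OCc2ccccc2)c1C/C=C\c1cc(OCc2ccccc2)c(OCc2ccccc2)c(OCc2ccccc2)c1 | intermediate

14 | tert-butyl{3,5-bis(benzyloxy)-2-[((2R,3S)-3-(3,4,5-tris(benzyloxy)phenyl)oxiran-2-yl)methyl]phenoxy}dimethylsilane (cis-epoxide) | CC(C)(C)[Si](C)(C)Oc1cc(OCc2ccccc2)cc(OCc2ccccc2)c1C[C@H]3O[C@H]3c1cc(OCc2ccccc2)c(OCc2ccccc2)c(OCc2ccccc2)c1 | intermediate

15 | 3,5-bis(benzyloxy)-2-{[(2R,3S)-3-(3,4,5-tris(benzyloxy)phenyl)oxiran-2-yl]methyl}phenol | Oc1cc(OCc2ccccc2)cc(OCc2ccccc2)c1C[C@H]3O[C@H]3c1cc(OCc2ccccc2)c(OCc2ccccc2)c(OCc2ccccc2)c1 | intermediate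

16 | seco-trimer: 7 with the 4β-arylthio group replaced by a C–C bond to the ring carbon of 15 ortho to its OH (C6 of the phenol); cis-epoxide and phenol intact | O=C(O[C@@H]1[C@@H](c5c(OCc9ccccc9)cc(OCc9ccccc9)c(C[C@H]7O[C@H]7c8cc(OCc9ccccc9)c(OCc9ccccc9)c(OCc9ccccc9)c8)c5O)c2c(OCc9ccccc9)cc(OCc9ccccc9)c([C@H]3c4c(OCc9ccccc9)cc(OCc9ccccc9)cc4O[C@H](c8cc(OCc9ccccc9)c(OCc9ccccc9)c(OCc9ccccc9)c8)[C@@H]3O)c2O[C@@H]1c8cc(OCc9ccccc9)c(OCc9ccccc9)c(OCc9ccccc9)c8)c8cc(OCc9ccccc9)c(OCc9ccccc9)c(OCc9ccccc9)c8 | intermediate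

17 | octadeca-O-benzyl ether of the target (all eighteen phenolic OH benzylated; 3-OH of the top and bottom units free) | O=C(O[C@@H]1[C@@H](c5c(OCc9ccccc9)cc(OCc9ccccc9)c6c5O[C@H](c8cc(OCc9ccccc9)c(OCc9ccccc9)c(OCc9ccccc9)c8)[C@H](O)C6)c2c(OCc9ccccc9)cc(OCc9ccccc9)c([C@H]3c4c(OCc9ccccc9)cc(OCc9ccccc9)cc4O[C@H](c8cc(OCc9ccccc9)c(OCc9ccccc9)c(OCc9ccccc9)c8)[C@@H]3O)c2O[C@@H]1c8cc(OCc9ccccc9)c(OCc9ccccc9)c(OCc9ccccc9)c8)c8cc(OCc9ccccc9)c(OCc9ccccc9)c(OCc9ccccc9)c8 | intermediate

18 | epigallocatechin-(4β→8)-epigallocatechin 3-O-gallate-(4β→8)-epigallocatechin | O=C(O[C@@H]1[C@@H](c2c(O)cc(O)c3c2O[C@H](c2cc(O)c(O)c(O)c2)[C@H](O)C3)c2c(O)cc(O)c([C@H]3c4c(O)cc(O)cc4O[C@H](c4cc(O)c(O)c(O)c4)[C@@H]3O)c2O[C@@H]1c1cc(O)c(O)c(O)c1)c1cc(O)c(O)c(O)c1 | target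

**Step count and risks**

Total: 13 steps. Longest linear sequence: 8 steps (steps 6 to 13); the epigallocatechin branch is 7 steps (1 to 5, 12, 13).

Steps most likely to fail:

1. Step 12. The cis-epoxide may be ionised by the silver salt or by the acid set free before the union is complete (rearrangement to a ketone, or loss of configuration at C2 through a benzylic cation), and the union may occur in part at the carbon between the two benzyloxy groups. The fallback separates union and oxidation, so that no epoxide is present when the interflavan bond is made. It sets out from 13 and 7 and comes back at 17. Compound 13 is desilylated (TBAF, AcOH, THF) to the (Z)-alkene phenol F1. F1 is united with 7 (AgBF4, 2,6-di-tert-butyl-4-methylpyridine, CH2Cl2/THF, −40 °C) to the seco-trimer (Z)-alkene phenol F2. The phenol is silylated in preference to the hindered secondary 3-OH of the top unit (TBSCl, Cs2CO3, DMF) to give the silyl ether F3. Epoxidation with (S,S)-(salen)MnCl, mCPBA and NMO at −78 °C should give the silylated cis-epoxide F4. TBAF/AcOH followed by CSA then closes the ring through 16 to 17.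

2. Step 10. Oxygen transfer from the manganese oxo species is stepwise, so rotation in the benzylic radical intermediate may leak to the trans-epoxide, and facial selection may be incomplete. The fallback gives up catalyst control; it sets out from 13 and comes back at 14. Stereospecific epoxidation with dimethyldioxirane (acetone, −20 °C) should give the racemic cis-epoxide, that is 14 together with its enantiomer F5. Preparative chromatography on a chiral stationary phase separates the two, and 14 continues in step 11.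

3. Step 9. The photostationary state may not be rich enough in the Z-isomer, or other photochemistry of the 1,3-diarylpropene may compete. The fallback builds the Z-alkene by olefination and coupling; it sets out from 12 and comes back at 13. Lemieux–Johnson cleavage of 12 (OsO4 cat., NaIO4, 2,6-lutidine, dioxane/H2O) gives the arylacetaldehyde F6 (aldehyde 8 is recovered). Stork–Zhao olefination (iodomethyltriphenylphosphonium iodide, NaN(SiMe3)2, THF/DMPU, −78 °C) should give the (Z)-vinyl iodide F7. Suzuki coupling with bought 3,4,5-tris(benzyloxy)phenylboronic acid F8 (Pd(PPh3)4, K3PO4, THF/H2O, 40 °C) proceeds with retention of alkene geometry and gives 13.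

**Further compounds**

F1 | step 12 | (Z)-3,5-bis(benzyloxy)-2-{3-[3,4,5-tris(benzyloxy)phenyl]prop-2-en-1-yl}phenol | Oc1cc(OCc2ccccc2)cc(OCc2ccccc2)c1C/C=C\c1cc(OCc2ccccc2)c(OCc2ccccc2)c(OCc2ccccc2)c1

F2 | step 12 | seco-trimer (Z)-alkene phenol: 7 with the 4β-arylthio group replaced by a C–C bond to the ring carbon of F1 ortho to its OH | O=C(O[C@@H]1[C@@H](c5c(OCc9ccccc9)cc(OCc9ccccc9)c(C/C=C\c8cc(OCc9ccccc9)c(OCc9ccccc9)c(OCc9ccccc9)c8)c5O)c2c(OCc9ccccc9)cc(OCc9ccccc9)c([C@H]3c4c(OCc9ccccc9)cc(OCc9ccccc9)cc4O[C@H](c8cc(OCc9ccccc9)c(OCc9ccccc9)c(OCc9ccccc9)c8)[C@@H]3O)c2O[C@@H]1c8cc(OCc9ccccc9)c(OCc9ccccc9)c(OCc9ccccc9)c8)c8cc(OCc9ccccc9)c(OCc9ccccc9)c(OCc9ccccc9)c8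

F3 | step 12 | tert-butyldimethylsilyl ether (at the phenol) of F2 | O=C(O[C@@H]1[C@@H](c5c(OCc9ccccc9)cc(OCc9ccccc9)c(C/C=C\c8cc(OCc9ccccc9)c(OCc9ccccc9)c(OCc9ccccc9)c8)c5O[Si](C)(C)C(C)(C)C)c2c(OCc9ccccc9)cc(OCc9ccccc9)c([C@H]3c4c(OCc9ccccc9)cc(OCc9ccccc9)cc4O[C@H](c8cc(OCc9ccccc9)c(OCc9ccccc9)c(OCc9ccccc9)c8)[C@@H]3O)c2O[C@@H]1c8cc(OCc9ccccc9)c(OCc9ccccc9)c(OCc9ccccc9)c8)c8cc(OCc9ccccc9)c(OCc9ccccc9)c(OCc9ccccc9)c8

F4 | step 12 | tert-butyldimethylsilyl ether (at the phenol) of 16, (2R,3S)-cis-epoxide | O=C(O[C@@H]1[C@@H](c5c(OCc9ccccc9)cc(OCc9ccccc9)c(C[C@H]7O[C@H]7c8cc(OCc9ccccc9)c(OCc9ccccc9)c(OCc9ccccc9)c8)c5O[Si](C)(C)C(C)(C)C)c2c(OCc9ccccc9)cc(OCc9ccccc9)c([C@H]3c4c(OCc9ccccc9)cc(OCc9ccccc9)cc4O[C@H](c8cc(OCc9ccccc9)c(OCc9ccccc9)c(OCc9ccccc9)c8)[C@@H]3O)c2O[C@@H]1c8cc(OCc9ccccc9)c(OCc9ccccc9)c(OCc9ccccc9)c8)c8cc(OCc9ccccc9)c(OCc9ccccc9)c(OCc9ccccc9)c8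

F5 | step 10 | enantiomer of 14, (2S,3R)-cis-epoxide | CC(C)(C)[Si](C)(C)Oc1cc(OCc2ccccc2)cc(OCc2ccccc2)c1C[C@@H]3O[C@@H]3c1cc(OCc2ccccc2)c(OCc2ccccc2)c(OCc2ccccc2)c1

F6 | step 9 | 2-[2,4-bis(benzyloxy)-6-(tert-butyldimethylsilyloxy)phenyl]acetaldehyde | CC(C)(C)[Si](C)(C)Oc1cc(OCc2ccccc2)cc(OCc2ccccc2)c1CC=O

F7 | step 9 | (Z)-vinyl iodide: {3,5-bis(benzyloxy)-2-[(Z)-3-iodoprop-2-en-1-yl]phenoxy}(tert-butyl)dimethylsilane | CC(C)(C)[Si](C)(C)Oc1cc(OCc2ccccc2)cc(OCc2ccccc2)c1C/C=C\I

F8 | step 9 | 3,4,5-tris(benzyloxy)phenylboronic acid (bought) | OB(O)c1cc(OCc2ccccc2)c(OCc2ccccc2)c(OCc2ccccc2)c1
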